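**Retrosynthetic overview**

1. The 28-membered ring (the only ring) contains one α-acyloxy carboxamide, C1(=O)–O–C2'H(n-Pr)–C1'(=O)–NH–C24 (chain numbered from the lactone carbonyl C1 to the CH2N carbon C24; C1'/C2' are the hydroxy-acid carbons). It is opened last into the C1 acid and C24 isocyanide of one chain plus butanal (Passerini), which forms C1'–C2' and O–C1 in one operation.
2. Seco isocyano acid 38 comes from formamide ester 35, made by B-alkyl Suzuki coupling at C17–C18 of the diene between dienyl triflate 22 (C1–C17) and alkene 33 (C18–C24). The diene is joined here, not at C15–C16, because the triflate geometry then fixes the 16Z olefin.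
3. Triflate 22: C2/C4 from desymmetrised meso-2,4-dimethylglutaric anhydride; C13 from the (S)-Roche ester (its CH2OH becomes C14); chain by copper-catalysed Grignard coupling and Wittig/hydrogenation; C14=C15 by Julia–Kocienski olefination with an (E)-enol triflate enal from methyl 4-methoxyacetoacetate.
4. Alkene 33: C20/C21 from 2-deoxy-D-ribose (via its dithioacetal); C23 and the C24–N bond from a copper-catalysed Henry reaction.
5. After ring closure, HF·pyridine removes the three TBS ethers.

Key step: step 30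

Assumption: in the three catalyst-controlled steps (1, 23 and 30) the catalyst antipode is taken to be the one that gives the configuration drawn; the sense is checked on the first run (Mosher ester, or comparison with material from the chiral-pool fallback), and the pseudo-enantiomer or enantiomer is used if it proves to be the other.

**Route**

Step 1
Reactants: 1 meso-2,4-dimethylglutaric anhydride
Product: 2 (2R,4S)-5-methoxy-2,4-dimethyl-5-oxopentanoic acid
Conditions: MeOH (10 equiv), (DHQD)2AQN (0.3 equiv), Et2O, −40 °C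
Reagents that add atoms: methanol, CO
Why: Cinchona-alkaloid-catalysed desymmetrising methanolysis of a meso anhydride, in which the catalyst directs methanol to the carbonyl on the (S)-carbon so that the ester sits on the future C2 and the free acid on the future C4.

Step 2
Reactants: 2 (2R,4S)-5-methoxy-2,4-dimethyl-5-oxopentanoic acid
Product: 3 methyl (2S,4R)-5-hydroxy-2,4-dimethylpentanoate
Conditions: BH3·SMe2, THF, −10 → 0 °C; used crude
Reagents that add atoms: none
Why: Chemoselective borane reduction of a carboxylic acid beside a methyl ester; the hydroxy ester is taken on at once because it lactonises on standing.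

Step 3
Reactants: 3 methyl (2S,4R)-5-hydroxy-2,4-dimethylpentanoate
Product: 4 methyl (2S,4R)-2,4-dimethyl-5-oxopentanoate
Conditions: (COCl)2, DMSO, CH2Cl2, −78 °C; iPr2NEt, −78 → −20 °C
Reagents that add atoms: none
Why: Swern oxidation, with low temperature and a hindered base to keep the α-methyl centre (future C4) intact.

Step 4
Reactants: 5 methyl (S)-3-hydroxy-2-methylpropanoate ((S)-Roche ester)
Product: 6 methyl (S)-3-(benzyloxy)-2-methylpropanoate
Conditions: BnOC(=NH)CCl3, TfOH (cat.), CH2Cl2/cyclohexane, rt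
Reagents that add atoms: benzyl 2,2,2-trichloroacetimidate, N=C(OCc1ccccc1)C(Cl)(Cl)Cl
Why: Acid-catalysed benzylation with the trichloroacetimidate, which avoids base and so cannot epimerise or eliminate the β-hydroxy ester.

Step 5
Reactants: 6 methyl (S)-3-(benzyloxy)-2-methylpropanoate
Product: 7 (R)-3-(benzyloxy)-2-methylpropan-1-ol
Conditions: LiAlH4, THF, 0 °C
Reagents that add atoms: none
Why: Hydride reduction of the ester to the primary alcohol (future C12); the centre is untouched and only its descriptor changes.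

Step 6
Reactants: 7 (R)-3-(benzyloxy)-2-methylpropan-1-ol
Product: 8 (S)-3-(benzyloxy)-2-methylpropyl 4-methylbenzenesulfonate
Conditions: TsCl, pyridine, 0 °C
Reagents that add atoms: 4-toluenesulfonyl chloride, Cc1ccc(cc1)S(Cl)(=O)=O
Why: Standard sulfonylation of a primary alcohol to give the electrophile for the sp3–sp3 coupling.

Step 7
Reactants: 8 (S)-3-(benzyloxy)-2-methylpropyl 4-methylbenzenesulfonate
Product: 9 benzyl (R)-9-chloro-2-methylnonyl ether
Conditions: Cl(CH2)6MgBr (1.5 equiv, preformed in THF), Li2CuCl4 (5 mol%), THF, −30 °C → rt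
Reagents that add atoms: 6-chlorohexylmagnesium bromide, ClCCCCCC[Mg]Br
Why: Kochi-type copper-catalysed Grignard–tosylate coupling forms C11–C12, and the alkyl chloride of the reagent is inert under these conditions.

Step 8
Reactants: 9 benzyl (R)-9-chloro-2-methylnonyl ether
Product: 11 [(R)-9-(benzyloxy)-8-methylnonyl]triphenylphosphonium iodide, via alkyl iodide 10 (not isolated)
Conditions: NaI, PPh3, MeCN, reflux
Reagents that add atoms: triphenylphosphine, c1ccccc1P(c1ccccc1)c1ccccc1; sodium iodide, [Na+].[I-]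
Why: Finkelstein exchange followed in the same pot by SN2 quaternisation of triphenylphosphine at the unhindered primary carbon (future C6).

Step 9
Reactants: 11 [(R)-9-(benzyloxy)-8-methylnonyl]triphenylphosphonium iodide; 4 methyl (2S,4R)-2,4-dimethyl-5-oxopentanoate
Product: 13 methyl (2S,4R,5Z,13R)-14-(benzyloxy)-2,4,13-trimethyltetradec-5-enoate, via phosphorus ylide 12 (not isolated)
Conditions: NaHMDS, THF, −78 → 0 °C; then 4, −78 °C → rt
Reagents that add atoms: none
Why: Wittig olefination with a non-stabilised ylide joins C5 to C6; the alkene geometry is irrelevant, and the ylide is consumed by the aldehyde faster than it can enolise the aldehyde or ester.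

Step 10
Reactants: 13 methyl (2S,4R,5Z,13R)-14-(benzyloxy)-2,4,13-trimethyltetradec-5-enoate
Product: 14 methyl (2S,4S,13R)-14-hydroxy-2,4,13-trimethyltetradecanoate
Conditions: H2 (1 atm), Pt/C, EtOAc; then Pd/C, H2, EtOH
Reagents that add atoms: none
Why: Catalytic hydrogenation over platinum saturates C5=C6 without the double-bond migration that would scramble allylic C4, and palladium then hydrogenolyses the benzyl ether.

Step 11
Reactants: 14 methyl (2S,4S,13R)-14-hydroxy-2,4,13-trimethyltetradecanoate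
Product: 15 methyl (2S,4S,13R)-2,4,13-trimethyl-14-[(1-phenyl-1H-tetrazol-5-yl)sulfanyl]tetradecanoate
Conditions: 1-phenyl-1H-tetrazole-5-thiol, PPh3, DIAD, THF, 0 °C → rt
Reagents that add atoms: 1-phenyl-1H-tetrazole-5-thiol, Sc1nnnn1-c1ccccc1
Why: Mitsunobu thioetherification of the primary alcohol at C14.

Step 12
Reactants: 15 methyl (2S,4S,13R)-2,4,13-trimethyl-14-[(1-phenyl-1H-tetrazol-5-yl)sulfanyl]tetradecanoate
Product: 16 methyl (2S,4S,13R)-2,4,13-trimethyl-14-[(1-phenyl-1H-tetrazol-5-yl)sulfonyl]tetradecanoate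
Conditions: (NH4)6Mo7O24·4H2O (10 mol%), 30% H2O2, EtOH, rt
Reagents that add atoms: hydrogen peroxide, OO
Why: Molybdate-catalysed oxidation of the sulfide to the sulfone, which leaves the ester alone.

Step 13
Reactants: 17 methyl 4-methoxy-3-oxobutanoate
Product: 18 methyl (E)-4-methoxy-3-{[(trifluoromethyl)sulfonyl]oxy}but-2-enoate
Conditions: Tf2O, aq. Me4NOH, toluene, 5 °C
Reagents that add atoms: trifluoromethanesulfonic anhydride, O=S(=O)(C(F)(F)F)OS(=O)(=O)C(F)(F)F
Why: O-triflation of the β-keto ester enolate, where the non-coordinating tetramethylammonium counter-ion gives the unchelated enolate and hence the (E)-enol triflate (OTf trans to the ester, CH2OMe cis to it).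

Step 14
Reactants: 18 methyl (E)-4-methoxy-3-{[(trifluoromethyl)sulfonyl]oxy}but-2-enoate
Product: 19 (E)-4-hydroxy-1-methoxybut-2-en-2-yl trifluoromethanesulfonate
Conditions: DIBAL-H (2.2 equiv), CH2Cl2, −78 °C
Reagents that add atoms: none
Why: 1,2-Reduction of the enoate to the allylic alcohol; vinyl triflates tolerate DIBAL-H at low temperature.

Step 15
Reactants: 19 (E)-4-hydroxy-1-methoxybut-2-en-2-yl trifluoromethanesulfonate
Product: 20 (E)-1-methoxy-4-oxobut-2-en-2-yl trifluoromethanesulfonate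
Conditions: MnO2, CH2Cl2, rt; used at once
Reagents that add atoms: none
Why: Neutral allylic oxidation with MnO2, which should preserve the olefin geometry.

Step 16
Reactants: 16 methyl (2S,4S,13R)-2,4,13-trimethyl-14-[(1-phenyl-1H-tetrazol-5-yl)sulfonyl]tetradecanoate; 20 (E)-1-methoxy-4-oxobut-2-en-2-yl trifluoromethanesulfonate
Product: 22 methyl (2S,4S,13R,14E,16E)-18-methoxy-2,4,13-trimethyl-17-{[(trifluoromethyl)sulfonyl]oxy}octadeca-14,16-dienoate, via potassium sulfonyl carbanion 21 (not isolated)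
Conditions: KHMDS (1.05 equiv), DME, −60 °C; then 20, −60 °C → rt
Reagents that add atoms: none
Why: Julia–Kocienski olefination (carbanion addition to the aldehyde, Smiles rearrangement, loss of SO2 and tetrazolate) forms C14=C15 with the E preference of phenyltetrazolyl sulfones under KHMDS/DME; the sulfone α-proton is far more acidic than the ester α-proton, and the vinyl triflate has no anti β-hydrogen to eliminate.

Step 17
Reactants: 23 2-deoxy-D-ribose
Product: 24 (2R,3S)-4-(1,3-dithian-2-yl)butane-1,2,3-triol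
Conditions: HS(CH2)3SH, conc. HCl, 0 °C
Reagents that add atoms: propane-1,3-dithiol, SCCCS
Why: Acid-catalysed dithioacetalisation opens the sugar to the acyclic triol and masks C23, leaving the two pool stereocentres (C20, C21) untouched.

Step 18
Reactants: 24 (2R,3S)-4-(1,3-dithian-2-yl)butane-1,2,3-triol
Product: 25 (2R,3S)-1,2,3-tris[(tert-butyldimethylsilyl)oxy]-4-(1,3-dithian-2-yl)butane
Conditions: TBSOTf (3.5 equiv), 2,6-lutidine, CH2Cl2, 0 °C → rt
Reagents that add atoms: tert-butyldimethylsilyl trifluoromethanesulfonate, CC(C)(C)[Si](C)(C)OS(=O)(=O)C(F)(F)F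
Why: Exhaustive silylation with the silyl triflate, which also covers the hindered vicinal secondary hydroxyls.

Step 19
Reactants: 25 (2R,3S)-1,2,3-tris[(tert-butyldimethylsilyl)oxy]-4-(1,3-dithian-2-yl)butane
Product: 26 (2R,3S)-2,3-bis[(tert-butyldimethylsilyl)oxy]-4-(1,3-dithian-2-yl)butan-1-ol
Conditions: HF·pyridine, pyridine, THF, 0 °C
Reagents that add atoms: none
Why: Buffered fluoride cleaves the primary silyl ether much faster than the two secondary ones, and the acidic medium prevents silyl migration.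

Step 20
Reactants: 26 (2R,3S)-2,3-bis[(tert-butyldimethylsilyl)oxy]-4-(1,3-dithian-2-yl)butan-1-ol
Product: 27 (2S,3S)-2,3-bis[(tert-butyldimethylsilyl)oxy]-4-(1,3-dithian-2-yl)butanal
Conditions: (COCl)2, DMSO, CH2Cl2, −78 °C; iPr2NEt, −78 → −30 °C
Reagents that add atoms: none
Why: Swern oxidation tolerates the dithiane, and the cold hindered-base work-up avoids epimerisation of the α-silyloxy aldehyde (C20).

Step 21
Reactants: 27 (2S,3S)-2,3-bis[(tert-butyldimethylsilyl)oxy]-4-(1,3-dithian-2-yl)butanal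
Product: 28 2-[(2S,3R)-2,3-bis[(tert-butyldimethylsilyl)oxy]pent-4-en-1-yl]-1,3-dithiane
Conditions: Ph3PCH3Br, KHMDS, THF, −78 → 0 °C
Reagents that add atoms: methyltriphenylphosphonium bromide, C[P+](c1ccccc1)(c1ccccc1)c1ccccc1.[Br-]
Why: Wittig methylenation adds C18 as the terminal vinyl carbon needed for the later hydroboration.

Step 22
Reactants: 28 2-[(2S,3R)-2,3-bis[(tert-butyldimethylsilyl)oxy]pent-4-en-1-yl]-1,3-dithiane
Product: 29 (3S,4R)-3,4-bis[(tert-butyldimethylsilyl)oxy]hex-5-enal
Conditions: MeI, CaCO3, MeCN/H2O (9:1), 45 °C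
Reagents that add atoms: water, O
Why: S-Alkylative hydrolysis of the dithiane frees the C23 aldehyde under near-neutral, non-oxidising conditions that spare the alkene and silyl ethers.

Step 23
Reactants: 29 (3S,4R)-3,4-bis[(tert-butyldimethylsilyl)oxy]hex-5-enal
Product: 30 (2S,4S,5R)-4,5-bis[(tert-butyldimethylsilyl)oxy]-1-nitrohept-6-en-2-ol
Conditions: MeNO2 (10 equiv), Cu(OAc)2·H2O (10 mol%), indane-fused bis(oxazoline) ligand (11 mol%, antipode for the (S)-nitro alcohol), EtOH, rt
Reagents that add atoms: nitromethane, C[N+](=O)[O-]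
Why: Copper acetate/bis(oxazoline)-catalysed asymmetric Henry reaction forms C23–C24 and brings in nitrogen; the C23 configuration is set by the ligand-controlled face of the copper-bound aldehyde, and the weakly basic acetate avoids β-elimination.

Step 24
Reactants: 30 (2S,4S,5R)-4,5-bis[(tert-butyldimethylsilyl)oxy]-1-nitrohept-6-en-2-ol
Product: 31 (2S,4S,5R)-1-amino-4,5-bis[(tert-butyldimethylsilyl)oxy]hept-6-en-2-ol
Conditions: Zn dust, AcOH, THF, 0 °C → rt; basic work-up
Reagents that add atoms: none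
Why: Dissolving-metal reduction of the aliphatic nitro group to the amine, acidic so that no retro-Henry occurs, and without hydrogenation of the vinyl group.

Step 25
Reactants: 31 (2S,4S,5R)-1-amino-4,5-bis[(tert-butyldimethylsilyl)oxy]hept-6-en-2-ol
Product: 32 N-[(2S,4S,5R)-4,5-bis[(tert-butyldimethylsilyl)oxy]-2-hydroxyhept-6-en-1-yl]formamide
Conditions: HCO2Et, 55 °C
Reagents that add atoms: ethyl formate, CCOC=O
Why: Aminolysis of ethyl formate formylates the amine selectively over the secondary alcohol.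

Step 26
Reactants: 32 N-[(2S,4S,5R)-4,5-bis[(tert-butyldimethylsilyl)oxy]-2-hydroxyhept-6-en-1-yl]formamide
Product: 33 N-[(2S,4S,5R)-2,4,5-tris[(tert-butyldimethylsilyl)oxy]hept-6-en-1-yl]formamide
Conditions: TBSCl, imidazole, DMF, rt
Reagents that add atoms: tert-butyldimethylsilyl chloride, CC(C)(C)[Si](C)(C)Cl
Why: Imidazole-promoted silylation of the C23 hydroxyl; the formamide is not silylated durably under these conditions.

Step 27
Reactants: 33 N-[(2S,4S,5R)-2,4,5-tris[(tert-butyldimethylsilyl)oxy]hept-6-en-1-yl]formamide; 22 methyl (2S,4S,13R,14E,16E)-18-methoxy-2,4,13-trimethyl-17-{[(trifluoromethyl)sulfonyl]oxy}octadeca-14,16-dienoate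
Product: 35 methyl (2S,4S,13R,14E,16Z,20R,21S,23S)-20,21,23-tris[(tert-butyldimethylsilyl)oxy]-24-formamido-17-(methoxymethyl)-2,4,13-trimethyltetracosa-14,16-dienoate, via alkylborane 34 (not isolated)
Conditions: 33 (1.3 equiv), 9-BBN dimer, THF, rt; aq. Cs2CO3; then 22, PdCl2(dppf)·CH2Cl2 (10 mol%), AsPh3, DMF, rt
Reagents that add atoms: none
Why: B-alkyl Suzuki–Miyaura coupling: anti-Markovnikov hydroboration of the terminal vinyl group, then palladium-catalysed coupling with the dienyl triflate with retention, so C18 arrives trans to C15 and the 16Z geometry follows from the triflate; the formamide N–H, ester and silyl ethers tolerate the mild base.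

Step 28
Reactants: 35 methyl (2S,4S,13R,14E,16Z,20R,21S,23S)-20,21,23-tris[(tert-butyldimethylsilyl)oxy]-24-formamido-17-(methoxymethyl)-2,4,13-trimethyltetracosa-14,16-dienoate
Product: 36 methyl (2S,4S,13R,14E,16Z,20R,21S,23S)-20,21,23-tris[(tert-butyldimethylsilyl)oxy]-24-isocyano-17-(methoxymethyl)-2,4,13-trimethyltetracosa-14,16-dienoate
Conditions: POCl3, Et3N, CH2Cl2, −30 → 0 °C
Reagents that add atoms: none
Why: Ugi dehydration of the N-alkylformamide to the isocyanide in a basic medium that leaves the silyl ethers, diene and ester untouched.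

Step 29
Reactants: 36 methyl (2S,4S,13R,14E,16Z,20R,21S,23S)-20,21,23-tris[(tert-butyldimethylsilyl)oxy]-24-isocyano-17-(methoxymethyl)-2,4,13-trimethyltetracosa-14,16-dienoate
Product: 38 (2S,4S,13R,14E,16Z,20R,21S,23S)-20,21,23-tris[(tert-butyldimethylsilyl)oxy]-24-isocyano-17-(methoxymethyl)-2,4,13-trimethyltetracosa-14,16-dienoic acid (seco isocyano acid), via lithium carboxylate 37 (not isolated)
Conditions: LiOH·H2O, THF/MeOH/H2O, rt; cold NaH2PO4 buffer (pH 5), extraction into toluene; the dried solution is used at once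
Reagents that add atoms: lithium hydroxide, [Li+].[OH-]
Why: Saponification of the methyl ester, to which the base-stable isocyanide and secondary silyl ethers are inert (as in the preparation of isocyanoacetate salts), with the acid released only at pH 5 and taken on at once to avoid hydration of the isocyanide.

Step 30
Reactants: 38 seco isocyano acid; 39 butanal
Product: 41 tris-TBS ether of the target macrocycle, via cyclic imidate 40 (not isolated)
Conditions: 38 in toluene added by syringe pump over 24 h to butanal (10 equiv) and (R,R)-(salen)AlCl (0.3 equiv) [salen = N,N'-bis(3,5-di-tert-butylsalicylidene)cyclohexane-1,2-diamine dianion], toluene, −40 °C, final concentration 1 mM; then → 0 °C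
Reagents that add atoms: none
Why: Proposed new method: the closest known reactions are the Passerini three-component macrocyclisation of ω-isocyano carboxylic acids with aldehydes and the (salen)AlCl-catalysed intermolecular Passerini reaction of aliphatic aldehydes, which are combined here for the first time. The C24 isocyanide carbon attacks butanal held on aluminium and hydrogen-bonded to the C1 acid (new C1'–C2' bond), and the carboxylate oxygen then adds to the nitrilium carbon to give cyclic imidate 40. That capture is the ring closure, a 27-membered head-to-tail closure through oxygen with C2' exocyclic, and the following Mumm 1,4 O-to-O acyl shift through a five-membered transition state enlarges the ring by one atom to the 28-membered depsi-lactam and makes the sequence irreversible. The only new stereocentre, C2', is set in the intermolecular C–C bond-forming event, so its (S) configuration rests on the chiral salen ligand on aluminium and not on the remote centres of the chain. Intramolecular nitrilium capture is favoured over oligomerisation by slow addition of 38 into excess butanal, and nothing else in 38 can interfere: all three hydroxyls are silylated, the acid is never activated (no epimerisation at C2), and the diene and allylic ether are inert to the weak Lewis acid.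

Step 31
Reactants: 41 tris-TBS ether of the target macrocycle
Product: 42 CNP0511044.2 (target)
Conditions: HF·pyridine, pyridine, THF, 0 °C → rt
Reagents that add atoms: none
Why: Buffered fluoride desilylation of the three secondary silyl ethers under mildly acidic conditions that avoid base-induced acyl migration of the α-acyloxy amide.

**Compound list**

1 | meso-2,4-dimethylglutaric anhydride | C[C@@H]1C[C@H](C)C(=O)OC1=O | starting material
2 | (2R,4S)-5-methoxy-2,4-dimethyl-5-oxopentanoic acid | COC(=O)[C@@H](C)C[C@@H](C)C(=O)O | intermediate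
3 | methyl (2S,4R)-5-hydroxy-2,4-dimethylpentanoate | COC(=O)[C@@H](C)C[C@@H](C)CO | intermediate
4 | methyl (2S,4R)-2,4-dimethyl-5-oxopentanoate | COC(=O)[C@@H](C)C[C@@H](C)C=O | intermediate
5 | methyl (S)-3-hydroxy-2-methylpropanoate | OC[C@H](C)C(=O)OC | starting material
6 | methyl (S)-3-(benzyloxy)-2-methylpropanoate | COC(=O)[C@@H](C)COCc1ccccc1 | intermediate
7 | (R)-3-(benzyloxy)-2-methylpropan-1-ol | OC[C@@H](C)COCc1ccccc1 | intermediate
8 | (S)-3-(benzyloxy)-2-methylpropyl 4-methylbenzenesulfonate | Cc1ccc(cc1)S(=O)(=O)OC[C@@H](C)COCc1ccccc1 | intermediate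
9 | benzyl (R)-9-chloro-2-methylnonyl ether | ClCCCCCCC[C@@H](C)COCc1ccccc1 | intermediate
10 | benzyl (R)-9-iodo-2-methylnonyl ether | ICCCCCCC[C@@H](C)COCc1ccccc1 | intermediate
11 | [(R)-9-(benzyloxy)-8-methylnonyl]triphenylphosphonium iodide | [I-].c1ccccc1[P+](c1ccccc1)(c1ccccc1)CCCCCCC[C@@H](C)COCc1ccccc1 | intermediate
12 | [(R)-9-(benzyloxy)-8-methylnonylidene]triphenylphosphorane | c1ccccc1P(c1ccccc1)(c1ccccc1)=CCCCCCC[C@@H](C)COCc1ccccc1 | intermediate
13 | methyl (2S,4R,5Z,13R)-14-(benzyloxy)-2,4,13-trimethyltetradec-5-enoate | COC(=O)[C@@H](C)C[C@@H](C)/C=C\CCCCCC[C@@H](C)COCc1ccccc1 | intermediate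
14 | methyl (2S,4S,13R)-14-hydroxy-2,4,13-trimethyltetradecanoate | COC(=O)[C@@H](C)C[C@@H](C)CCCCCCCC[C@@H](C)CO | intermediate
15 | methyl (2S,4S,13R)-2,4,13-trimethyl-14-[(1-phenyl-1H-tetrazol-5-yl)sulfanyl]tetradecanoate | COC(=O)[C@@H](C)C[C@@H](C)CCCCCCCC[C@@H](C)CSc1nnnn1-c1ccccc1 | intermediate
16 | methyl (2S,4S,13R)-2,4,13-trimethyl-14-[(1-phenyl-1H-tetrazol-5-yl)sulfonyl]tetradecanoate | COC(=O)[C@@H](C)C[C@@H](C)CCCCCCCC[C@@H](C)CS(=O)(=O)c1nnnn1-c1ccccc1 | intermediate
17 | methyl 4-methoxy-3-oxobutanoate | COCC(=O)CC(=O)OC | starting material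
18 | methyl (E)-4-methoxy-3-{[(trifluoromethyl)sulfonyl]oxy}but-2-enoate | COC(=O)/C=C(\COC)OS(=O)(=O)C(F)(F)F | intermediate
19 | (E)-4-hydroxy-1-methoxybut-2-en-2-yl trifluoromethanesulfonate | OC/C=C(\COC)OS(=O)(=O)C(F)(F)F | intermediate
20 | (E)-1-methoxy-4-oxobut-2-en-2-yl trifluoromethanesulfonate | O=C/C=C(\COC)OS(=O)(=O)C(F)(F)F | intermediate
21 | potassium α-sulfonyl carbanion of 16 (C14 metalated) | [K+].COC(=O)[C@@H](C)C[C@@H](C)CCCCCCCC[C@@H](C)[CH-]S(=O)(=O)c1nnnn1-c1ccccc1 | intermediate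
22 | methyl (2S,4S,13R,14E,16E)-18-methoxy-2,4,13-trimethyl-17-{[(trifluoromethyl)sulfonyl]oxy}octadeca-14,16-dienoate (C1–C17 dienyl triflate) | COC(=O)[C@@H](C)C[C@@H](C)CCCCCCCC[C@@H](C)/C=C/C=C(\COC)OS(=O)(=O)C(F)(F)F | intermediate
23 | 2-deoxy-D-ribose | OC[C@@H](O)[C@@H](O)CC=O | starting material
24 | (2R,3S)-4-(1,3-dithian-2-yl)butane-1,2,3-triol | OC[C@@H](O)[C@@H](O)CC1SCCCS1 | intermediate
25 | (2R,3S)-1,2,3-tris[(tert-butyldimethylsilyl)oxy]-4-(1,3-dithian-2-yl)butane | CC(C)(C)[Si](C)(C)OC[C@@H](O[Si](C)(C)C(C)(C)C)[C@@H](O[Si](C)(C)C(C)(C)C)CC1SCCCS1 | intermediate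
26 | (2R,3S)-2,3-bis[(tert-butyldimethylsilyl)oxy]-4-(1,3-dithian-2-yl)butan-1-ol | OC[C@@H](O[Si](C)(C)C(C)(C)C)[C@@H](O[Si](C)(C)C(C)(C)C)CC1SCCCS1 | intermediate
27 | (2S,3S)-2,3-bis[(tert-butyldimethylsilyl)oxy]-4-(1,3-dithian-2-yl)butanal | O=C[C@@H](O[Si](C)(C)C(C)(C)C)[C@@H](O[Si](C)(C)C(C)(C)C)CC1SCCCS1 | intermediate
28 | 2-[(2S,3R)-2,3-bis[(tert-butyldimethylsilyl)oxy]pent-4-en-1-yl]-1,3-dithiane | C=C[C@@H](O[Si](C)(C)C(C)(C)C)[C@@H](O[Si](C)(C)C(C)(C)C)CC1SCCCS1 | intermediate
29 | (3S,4R)-3,4-bis[(tert-butyldimethylsilyl)oxy]hex-5-enal | C=C[C@@H](O[Si](C)(C)C(C)(C)C)[C@@H](O[Si](C)(C)C(C)(C)C)CC=O | intermediate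
30 | (2S,4S,5R)-4,5-bis[(tert-butyldimethylsilyl)oxy]-1-nitrohept-6-en-2-ol | C=C[C@@H](O[Si](C)(C)C(C)(C)C)[C@@H](O[Si](C)(C)C(C)(C)C)C[C@H](O)C[N+](=O)[O-] | intermediate
31 | (2S,4S,5R)-1-amino-4,5-bis[(tert-butyldimethylsilyl)oxy]hept-6-en-2-ol | C=C[C@@H](O[Si](C)(C)C(C)(C)C)[C@@H](O[Si](C)(C)C(C)(C)C)C[C@H](O)CN | intermediate
32 | N-[(2S,4S,5R)-4,5-bis[(tert-butyldimethylsilyl)oxy]-2-hydroxyhept-6-en-1-yl]formamide | C=C[C@@H](O[Si](C)(C)C(C)(C)C)[C@@H](O[Si](C)(C)C(C)(C)C)C[C@H](O)CNC=O | intermediate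
33 | N-[(2S,4S,5R)-2,4,5-tris[(tert-butyldimethylsilyl)oxy]hept-6-en-1-yl]formamide (C18–C24 alkene) | C=C[C@@H](O[Si](C)(C)C(C)(C)C)[C@@H](O[Si](C)(C)C(C)(C)C)C[C@H](O[Si](C)(C)C(C)(C)C)CNC=O | intermediate
34 | B-alkyl-9-borabicyclo[3.3.1]nonane from 33 (boron on C18) | C1CCC2CCCC1B2CC[C@@H](O[Si](C)(C)C(C)(C)C)[C@@H](O[Si](C)(C)C(C)(C)C)C[C@H](O[Si](C)(C)C(C)(C)C)CNC=O | intermediate
35 | methyl (2S,4S,13R,14E,16Z,20R,21S,23S)-20,21,23-tris[(tert-butyldimethylsilyl)oxy]-24-formamido-17-(methoxymethyl)-2,4,13-trimethyltetracosa-14,16-dienoate | COC(=O)[C@@H](C)C[C@@H](C)CCCCCCCC[C@@H](C)/C=C/C=C(\COC)CC[C@@H](O[Si](C)(C)C(C)(C)C)[C@@H](O[Si](C)(C)C(C)(C)C)C[C@H](O[Si](C)(C)C(C)(C)C)CNC=O | intermediate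
36 | methyl ester of the seco isocyano acid (24-isocyano analogue of 35) | COC(=O)[C@@H](C)C[C@@H](C)CCCCCCCC[C@@H](C)/C=C/C=C(\COC)CC[C@@H](O[Si](C)(C)C(C)(C)C)[C@@H](O[Si](C)(C)C(C)(C)C)C[C@H](O[Si](C)(C)C(C)(C)C)C[N+]#[C-] | intermediate
37 | lithium carboxylate of 38 | [Li+].[O-]C(=O)[C@@H](C)C[C@@H](C)CCCCCCCC[C@@H](C)/C=C/C=C(\COC)CC[C@@H](O[Si](C)(C)C(C)(C)C)[C@@H](O[Si](C)(C)C(C)(C)C)C[C@H](O[Si](C)(C)C(C)(C)C)C[N+]#[C-] | intermediate
38 | (2S,4S,13R,14E,16Z,20R,21S,23S)-20,21,23-tris[(tert-butyldimethylsilyl)oxy]-24-isocyano-17-(methoxymethyl)-2,4,13-trimethyltetracosa-14,16-dienoic acid (seco isocyano acid, key-step precursor) | OC(=O)[C@@H](C)C[C@@H](C)CCCCCCCC[C@@H](C)/C=C/C=C(\COC)CC[C@@H](O[Si](C)(C)C(C)(C)C)[C@@H](O[Si](C)(C)C(C)(C)C)C[C@H](O[Si](C)(C)C(C)(C)C)C[N+]#[C-] | intermediate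
39 | butanal | CCCC=O | starting material
40 | 27-membered cyclic imidate (C1 carboxylate oxygen on C1', C1'=N–C24, exocyclic (S)-C2'H(OH)Pr) | O=C1[C@@H](C)C[C@@H](C)CCCCCCCC[C@@H](C)/C=C/C=C(\COC)CC[C@@H](O[Si](C)(C)C(C)(C)C)[C@@H](O[Si](C)(C)C(C)(C)C)C[C@H](O[Si](C)(C)C(C)(C)C)CN=C(O1)[C@@H](O)CCC | intermediate
41 | tris-TBS ether of the target macrocycle (28-membered depsi-lactam, (S) at C2') | CCC[C@@H]1OC(=O)[C@@H](C)C[C@@H](C)CCCCCCCC[C@@H](C)/C=C/C=C(\COC)CC[C@@H](O[Si](C)(C)C(C)(C)C)[C@@H](O[Si](C)(C)C(C)(C)C)C[C@H](O[Si](C)(C)C(C)(C)C)CNC1=O | intermediate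
42 | CNP0511044.2 | CCC[C@@H]1OC(=O)[C@@H](C)C[C@@H](C)CCCCCCCC[C@@H](C)/C=C/C=C(\COC)CC[C@@H](O)[C@@H](O)C[C@H](O)CNC1=O | target

**Step count**

Total: 31 steps. Longest linear sequence: 15 steps (steps 4–12, 16, 27–31 from the (S)-Roche ester; the line from 2-deoxy-D-ribose, steps 17–31, is equally long).

**Steps most likely to fail**

1. Step 30 (Passerini macrocyclisation). What may go wrong: at high dilution the uncatalysed background reaction may outrun the aluminium-bound pathway and erode facial selectivity at C2'; intermolecular nitrilium capture may give oligomers; or the isocyanide may be hydrated by its own acid before it meets butanal. Fallback (known chemistry, C2' from the chiral pool, ring closed by macrolactonisation): it sets out from nitro alcohol 30 and returns at 41. Compound 30 is silylated (TBSCl, imidazole, DMF) to the nitro tris-silyl ether F1, which is reduced with Zn/AcOH to the amine F2. EDC/HOBt coupling of F2 with (S)-2-hydroxypentanoic acid gives the α-hydroxy amide F3. Hydroboration of F3 with 9-BBN and Suzuki coupling with triflate 22 under the conditions of step 27 gives the methyl ester F4, and LiOH then gives the seco hydroxy acid F5. Yamaguchi macrolactonisation of F5 (2,4,6-trichlorobenzoyl chloride, Et3N, then DMAP, toluene, high dilution) forms the C1–O bond and delivers 41, which continues with step 31.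

2. Step 16 (Julia–Kocienski olefination with the triflate enal). What may go wrong: the sulfonyl carbanion or the amide base may attack the vinyl triflate (loss of the triflate by addition–elimination or S–O cleavage), and E selectivity at C14=C15 may erode with a conjugated aldehyde. Fallback (reversed order, so that no vinyl triflate meets a carbanion): it sets out from alkene 33 and triflate alcohol 19 and returns at 35. Compound 33 is hydroborated with 9-BBN and coupled with 19 (PdCl2(dppf)·CH2Cl2, AsPh3, aq. Cs2CO3, DMF) to the (Z)-allylic alcohol F6, which MnO2 oxidises to the enal F7. Julia–Kocienski olefination of sulfone 16 with F7 (KHMDS 2.2 equiv, the extra equivalent for the formamide N–H, DME, −60 °C) gives 35 directly, and the route continues with step 28.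

3. Step 23 (asymmetric Henry reaction). What may go wrong: poor facial selectivity at C23 if the ligand and the β-silyloxy stereocentre are mismatched, or base-induced β-elimination of silanol from the aldehyde. Fallback (epoxide resolution in place of catalyst-controlled addition): it sets out from aldehyde 29 and returns at 31. Corey–Chaykovsky methylenation of 29 (Me3S+ I−, KHMDS, THF, −10 °C) gives the terminal epoxide F8 as both C23 epimers. Hydrolytic kinetic resolution with (S,S)-(salen)Co(OAc) and 0.55 equiv water hydrolyses the (R)-epoxide to the diol F10 and leaves the (S)-epoxide F9. Opening of F9 at C24 with NH3 in MeOH gives amino alcohol 31, and the route continues with step 25.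

**Further compounds**

F1 | step 30 | (2S,4S,5R)-2,4,5-tris[(tert-butyldimethylsilyl)oxy]-1-nitrohept-6-ene | C=C[C@@H](O[Si](C)(C)C(C)(C)C)[C@@H](O[Si](C)(C)C(C)(C)C)C[C@H](O[Si](C)(C)C(C)(C)C)C[N+](=O)[O-]
F2 | step 30 | (2S,4S,5R)-2,4,5-tris[(tert-butyldimethylsilyl)oxy]hept-6-en-1-amine | C=C[C@@H](O[Si](C)(C)C(C)(C)C)[C@@H](O[Si](C)(C)C(C)(C)C)C[C@H](O[Si](C)(C)C(C)(C)C)CN
F3 | step 30 | (S)-2-hydroxy-N-[(2S,4S,5R)-2,4,5-tris[(tert-butyldimethylsilyl)oxy]hept-6-en-1-yl]pentanamide | C=C[C@@H](O[Si](C)(C)C(C)(C)C)[C@@H](O[Si](C)(C)C(C)(C)C)C[C@H](O[Si](C)(C)C(C)(C)C)CNC(=O)[C@@H](O)CCC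
F4 | step 30 | methyl ester of the seco hydroxy acid (N-[(S)-2-hydroxypentanoyl] analogue of 35) | COC(=O)[C@@H](C)C[C@@H](C)CCCCCCCC[C@@H](C)/C=C/C=C(\COC)CC[C@@H](O[Si](C)(C)C(C)(C)C)[C@@H](O[Si](C)(C)C(C)(C)C)C[C@H](O[Si](C)(C)C(C)(C)C)CNC(=O)[C@@H](O)CCC
F5 | step 30 | seco hydroxy acid (C1 acid, free C2' hydroxyl) | OC(=O)[C@@H](C)C[C@@H](C)CCCCCCCC[C@@H](C)/C=C/C=C(\COC)CC[C@@H](O[Si](C)(C)C(C)(C)C)[C@@H](O[Si](C)(C)C(C)(C)C)C[C@H](O[Si](C)(C)C(C)(C)C)CNC(=O)[C@@H](O)CCC
F6 | step 16 | N-[(2S,4S,5R,8Z)-2,4,5-tris[(tert-butyldimethylsilyl)oxy]-10-hydroxy-8-(methoxymethyl)dec-8-en-1-yl]formamide | OC/C=C(\COC)CC[C@@H](O[Si](C)(C)C(C)(C)C)[C@@H](O[Si](C)(C)C(C)(C)C)C[C@H](O[Si](C)(C)C(C)(C)C)CNC=O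
F7 | step 16 | N-[(2S,4S,5R,8Z)-2,4,5-tris[(tert-butyldimethylsilyl)oxy]-8-(methoxymethyl)-10-oxodec-8-en-1-yl]formamide | O=C/C=C(\COC)CC[C@@H](O[Si](C)(C)C(C)(C)C)[C@@H](O[Si](C)(C)C(C)(C)C)C[C@H](O[Si](C)(C)C(C)(C)C)CNC=O
F8 | step 23 | 2-[(2S,3R)-2,3-bis[(tert-butyldimethylsilyl)oxy]pent-4-en-1-yl]oxirane, both epimers at the oxirane carbon | C=C[C@@H](O[Si](C)(C)C(C)(C)C)[C@@H](O[Si](C)(C)C(C)(C)C)CC1CO1
F9 | step 23 | (S)-2-[(2S,3R)-2,3-bis[(tert-butyldimethylsilyl)oxy]pent-4-en-1-yl]oxirane | C=C[C@@H](O[Si](C)(C)C(C)(C)C)[C@@H](O[Si](C)(C)C(C)(C)C)C[C@H]1CO1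
F10 | step 23 | (2R,4S,5R)-4,5-bis[(tert-butyldimethylsilyl)oxy]hept-6-ene-1,2-diol | C=C[C@@H](O[Si](C)(C)C(C)(C)C)[C@@H](O[Si](C)(C)C(C)(C)C)C[C@@H](O)CO
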